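G stands at 0.0050 M and D at 5.50 mM, while J comes to 7.50 mM by steady dosing over 12 s.

G 0.0050 M; D 5.50 mM; J 7.50 mM (fed, over 12 s); time 3.0 min

    D + X → D.X (k1 = 47.6 M⁻¹ s⁻¹)
    X → L (k2 = 0.0219 s⁻¹)
    G → X (k3 = 0.0101 s⁻¹)
    J + X → J.X (k4 = 509 M⁻¹ s⁻¹)

- the reaction counts as stopped when no species that holds the G changes by six tenths of a point or more over the second half of the time
- run time (flask): 3.0 min

1. at 3.0 min, what has stopped the reaction, if anything has (J has run out first / all of G has reacted / it is still moving / D has run out first)
2. D.X at 3.0 min, in percent of the G charged
3. J.X at 3.0 min, in percent of the G charged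

- I work in fractions of the G charged and freeze D at its charge. The rates of D.X and J.X both hold X, so their quotient drops X and time, and D.X grows in step with the logarithm of J's fall.
- The slope is 47.6 M⁻¹ s⁻¹ times the D charge over 509 M⁻¹ s⁻¹ times the G charge: the fraction of G charged that ends as D.X for each unit of ln(J before / J after), a selectivity factor scaled by the charges, 0.103.
- Step by step: the step from G holds no other species on its left, so 83.8% of the G charged has passed by 3.0 min, and the J charge is 1.50 G charges.
- If all that has passed went to J.X, J would stand at 44.2% of its charge, which gives D.X 8.41%. Correcting J to 49.8% gives D.X 7.18% and J.X 76.6%.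
- Freezing D is an approximation: by my figure D loses 6.53% of its charge. G still falls 24 percentage points in the second half, so I say the flask is still moving.
- One number is not quite enough. While 11.4% of G passes during the feed, J stands below its charge, so I expect more D.X than my figure.
- The forecast says it is still moving, with D.X 8% and J.X 75.1%, noting that “G was still dropping by tens of points”. Its D.X lies 0.82 points above mine.
- The flask at 3.0 min reads: it is still moving, with D.X 7.90% and J.X 75.1%. At the end of the feed, 0.200 min, this flask holds D.X 1.70% and J 93.8% of its charge. Adding 0.103, scaled by the mean D left, times J's logarithmic fall from there gives 7.90%. The neighbour flask with 0.0019 M of J keeps the same 0.103, and its J left, 0.845%, with D at 62.8%, gives 40.0%, where that flask stands at D.X 40.9%.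

All constants were chosen freely; the rest is arithmetic.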